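**Retrosynthetic overview**

1. Feature: in the five-carbon chain between the rings, the carbinol carbon on chromene C6 carries a CH3 group and the chain CH2, and these differ only by the CH2–CH(methine) bond. Cutting that bond leaves an achiral 2-arylpropan-2-ol on chromene C6 with two enantiotopic methyl groups, in which both stereocentres are latent.
2. Key disconnection: the CH2–CH bond, made by C–H insertion of a benzofuran-2-yl rhodium carbene tied to the carbinol oxygen as its diazoacetate ester. The γ-lactone is temporary, and its carbonyl carbon is cut down to the methine CH3 (C=O → CH2OH → CH2I → CH3).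
3. Diazo ester 19 comes from carbinol 6 (chromene: formylation, MeMgBr, MnO2, MeMgBr) and acid 15 (2,4-dihydroxyacetophenone: iodination, Sonogashira annulation with but-3-yn-1-ol, oxidation, silylation), followed by esterification and diazo transfer.
4. Ring order: the pyran ring comes with the starting chromene, the furan ring of the benzofuran is closed in step 6, and the γ-lactone ring is closed in step 11 and opened in step 12.

Key step: step 11

Assumption: Rh2(S-PTTL)4 (dirhodium tetrakis[N-phthaloyl-(S)-tert-leucinate]) is taken to give the (3S,5S)-lactone; if the sense of induction is the opposite, Rh2(R-PTTL)4 is used in the same way.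

**Route**

Step 1
Reactants: 1 7-methoxy-2,2-dimethyl-2H-chromene
Product: 3 7-methoxy-2,2-dimethyl-2H-chromene-6-carbaldehyde, via aryl iminium salt 2 (not isolated)
Conditions: POCl3, DMF, 0 → 60 °C; then aq. NaOAc
Reagents that add atoms: N,N-dimethylformamide, CN(C)C=O; water, O
Why: Vilsmeier–Haack formylation should attack C6, which is para to the ring oxygen, ortho to the methoxy group and the least hindered activated position, and the chloroiminium electrophile needs no protic or Lewis acid, so the acid-sensitive C3=C4 bond next to the gem-dimethyl carbon should stay intact.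

Step 2
Reactants: 3 7-methoxy-2,2-dimethyl-2H-chromene-6-carbaldehyde
Product: 4 1-(7-methoxy-2,2-dimethyl-2H-chromen-6-yl)ethanol (racemic)
Conditions: MeMgBr, THF, 0 °C; aq. NH4Cl
Reagents that add atoms: methylmagnesium bromide, C[Mg]Br
Why: Grignard addition to an aryl aldehyde gives the secondary benzylic alcohol, whose stereocentre is removed in step 3.

Step 3
Reactants: 4 1-(7-methoxy-2,2-dimethyl-2H-chromen-6-yl)ethanol
Product: 5 1-(7-methoxy-2,2-dimethyl-2H-chromen-6-yl)ethanone
Conditions: MnO2, CH2Cl2, rt
Reagents that add atoms: none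
Why: MnO2 oxidises benzylic alcohols selectively and should leave the chromene double bond and the electron-rich ring untouched.

Step 4
Reactants: 5 1-(7-methoxy-2,2-dimethyl-2H-chromen-6-yl)ethanone
Product: 6 2-(7-methoxy-2,2-dimethyl-2H-chromen-6-yl)propan-2-ol
Conditions: MeMgBr, THF, 0 °C → rt; aq. NH4Cl
Reagents that add atoms: methylmagnesium bromide, C[Mg]Br
Why: Grignard addition to the aryl methyl ketone, helped by chelation to the ortho methoxy group, gives the tertiary carbinol with two enantiotopic methyl groups, and the near-neutral work-up avoids dehydration of this ionisable alcohol.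

Step 5
Reactants: 7 2,4-dihydroxyacetophenone
Product: 8 1-(2,4-dihydroxy-5-iodophenyl)ethanone
Conditions: ICl, AcOH, rt
Reagents that add atoms: iodine monochloride, ClI
Why: Electrophilic aromatic iodination should go to C5, para to the hydrogen-bonded 2-OH and ortho to the free 4-OH, because C3 lies between two oxygen substituents and is more hindered.

Step 6
Reactants: 8 1-(2,4-dihydroxy-5-iodophenyl)ethanone; 9 but-3-yn-1-ol
Product: 11 1-[6-hydroxy-2-(2-hydroxyethyl)benzofuran-5-yl]ethanone, via alkynylphenol 10 (not isolated)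
Conditions: PdCl2(PPh3)2 (3 mol %), CuI (5 mol %), Et3N, DMF, 70 °C
Reagents that add atoms: none
Why: Sonogashira coupling followed by 5-endo-dig cycloisomerisation of the ortho-alkynylphenol closes the furan ring through the only hydroxyl ortho to the alkyne, while the other hydroxyl is para to it and held in a hydrogen bond to the acetyl group.

Step 7
Reactants: 11 1-[6-hydroxy-2-(2-hydroxyethyl)benzofuran-5-yl]ethanone
Product: 13 2-(5-acetyl-6-hydroxybenzofuran-2-yl)acetic acid, via arylacetaldehyde 12 (not isolated)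
Conditions: CrO3, H2SO4, acetone–H2O, 0 °C
Reagents that add atoms: water, O
Why: Chromic acid (Jones) oxidation takes the primary alcohol through the aldehyde hydrate to the arylacetic acid, a standard way from 2-(benzofuran-2-yl)ethanols, and the phenol is deactivated by the hydrogen-bonded ortho acetyl group.

Step 8
Reactants: 13 2-(5-acetyl-6-hydroxybenzofuran-2-yl)acetic acid
Product: 15 2-[5-acetyl-6-(triisopropylsilyloxy)benzofuran-2-yl]acetic acid, via bis-silyl compound 14 (not isolated)
Conditions: TIPSCl, imidazole, DMF, rt; then AcOH–THF–H2O, rt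
Reagents that add atoms: triisopropylsilyl chloride, CC(C)[Si](Cl)(C(C)C)C(C)C
Why: Silylation covers phenol and acid, and the silyl ester is hydrolysed much faster than the aryl silyl ether in aqueous acetic acid; TIPS is chosen over TBS because it should better withstand DBU, hydride and O-to-O migration in steps 10 and 12.

Step 9
Reactants: 15 2-[5-acetyl-6-(triisopropylsilyloxy)benzofuran-2-yl]acetic acid; 6 2-(7-methoxy-2,2-dimethyl-2H-chromen-6-yl)propan-2-ol
Product: 18 2-(7-methoxy-2,2-dimethyl-2H-chromen-6-yl)propan-2-yl 2-[5-acetyl-6-(triisopropylsilyloxy)benzofuran-2-yl]acetate, via acid chloride 16 (not isolated), via lithium alkoxide 17 (not isolated)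
Conditions: 15, (COCl)2, DMF (cat.), CH2Cl2, 0 °C → rt, evaporate; 6, n-BuLi (1.0 equiv), THF, −78 °C; combine, −78 → 0 °C; aq. NaHCO3
Reagents that add atoms: none
Why: Acylation of a preformed lithium alkoxide with an acid chloride is the established way to esters of acid-labile tertiary benzylic alcohols because no acid is present at any time, and if the acid chloride first loses HCl to the aryl ketene, addition of the alkoxide to the ketene leads to the same ester.

Step 10
Reactants: 18 the arylacetate ester
Product: 19 2-(7-methoxy-2,2-dimethyl-2H-chromen-6-yl)propan-2-yl 2-[5-acetyl-6-(triisopropylsilyloxy)benzofuran-2-yl]-2-diazoacetate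
Conditions: p-ABSA, DBU, MeCN (dry), 0 °C → rt
Reagents that add atoms: 4-acetamidobenzenesulfonyl azide (p-ABSA), CC(=O)Nc1ccc(cc1)S(=O)(=O)N=[N+]=[N-]
Why: Regitz diazo transfer should take place at the ester α-CH2, the most acidic position between carbonyl and benzofuran, while the acetyl methyl group does not undergo transfer without prior activation.

Step 11
Reactants: 19 the diazo ester
Product: 20 (3S,5S)-3-[5-acetyl-6-(triisopropylsilyloxy)benzofuran-2-yl]-5-(7-methoxy-2,2-dimethyl-2H-chromen-6-yl)-5-methyldihydrofuran-2(3H)-one (benzofuranyl trans to chromenyl)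
Conditions: Rh2(S-PTTL)4 (2 mol %), 4 Å MS, 2,2-dimethylbutane–PhCF3 (3:1), 0 °C → rt, 19 added over 6 h
Reagents that add atoms: none
Why: Proposed new method: Rh2(S-PTTL)4 expels N2 from 19, and the donor–acceptor rhodium carbene should insert into a C–H bond of one of the two methyl groups through a concerted, asynchronous three-centre transition state with hydride-transfer character, which forms the CH2–CH bond. The closest known reaction types are 1,5 C–H insertions of aryldiazoacetates to γ-lactones with chiral divalent rhodium carboxylates, insertion into the methyl groups of tert-alkyl diazoesters, and enantiotopic-group-selective carbene insertions, but a choice between the two enantiotopic methyl groups of a tertiary ester has not been shown. The γ-lactone closes by 1,5-insertion through a five-membered transition ring from the E ester rotamer, and because the carbinol carbon bears no hydrogen a β-lactone cannot form. The quaternary centre (lactone C5) is set by the choice of the pro-S methyl group inside the chiral carboxylate pocket, and the methine centre (lactone C3) by the carbene face that meets this C–H bond, with the benzofuranyl group turned away from the chromenyl group to give the trans lactone; lactone C3 is epimerisable, so a cis fraction could be equilibrated with DBU and recycled. The step needs chemoselectivity for a primary C–H bond over the electron-rich chromene ring, its C3=C4 bond and the ether and ketone oxygens: the only aromatic carbon within five-ring reach is the fully substituted C6 hemmed in by the ortho OMe group, the free ortho carbon C5 is meta to both ring oxygens, the gem-dimethyl group shields the C3=C4 bond, and slow addition keeps carbene dimerisation and intermolecular reactions down. The remaining risks are the low reactivity of primary C–H bonds and ionisation of the tertiary benzylic lactone, which the hydrocarbon-rich solvent, the molecular sieves and the low temperature are meant to limit.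

Step 12
Reactants: 20 the trans lactone
Product: 21 (2R,4S)-2-[5-(1-hydroxyethyl)-6-(triisopropylsilyloxy)benzofuran-2-yl]-4-(7-methoxy-2,2-dimethyl-2H-chromen-6-yl)pentane-1,4-diol (both epimers at the hydroxyethyl carbon)
Conditions: LiAlH4, THF, −40 → 0 °C (20 added to the hydride); aq. potassium sodium tartrate
Reagents that add atoms: none
Why: LiAlH4 reduces the lactone to the 1,4-diol and the ketone to the carbinol, and inverse addition at low temperature should make hydride attack faster than enolisation, so the methine centre is not epimerised and neither stereocentre is a reacting atom (the descriptor change at the methine is only a change of priorities).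

Step 13
Reactants: 21 the triol
Product: 22 1-[2-[(2R,4S)-1,4-dihydroxy-4-(7-methoxy-2,2-dimethyl-2H-chromen-6-yl)pentan-2-yl]-6-(triisopropylsilyloxy)benzofuran-5-yl]ethanone
Conditions: MnO2, CH2Cl2, rt
Reagents that add atoms: none
Why: MnO2 oxidises only the benzylic secondary alcohol back to the acetyl group, so the activation in step 14 does not have to tell the primary alcohol from a reactive, electron-rich benzylic alcohol.

Step 14
Reactants: 22 the keto diol
Product: 23 1-[2-[(2S,4S)-4-hydroxy-1-iodo-4-(7-methoxy-2,2-dimethyl-2H-chromen-6-yl)pentan-2-yl]-6-(triisopropylsilyloxy)benzofuran-5-yl]ethanone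
Conditions: I2, PPh3, imidazole, CH2Cl2, 0 °C; filtered through basic alumina and used at once
Reagents that add atoms: iodine, II
Why: Appel-type iodination converts the primary alcohol by SN2 displacement of its alkoxyphosphonium by iodide, while the tertiary alcohol beside the ortho-substituted ring is too hindered to be activated at 0 °C, and imidazole keeps the medium free of acid.

Step 15
Reactants: 23 the primary iodide
Product: 24 1-[2-[(2S,4S)-4-hydroxy-4-(7-methoxy-2,2-dimethyl-2H-chromen-6-yl)pentan-2-yl]-6-(triisopropylsilyloxy)benzofuran-5-yl]ethanone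
Conditions: Bu3SnH (0.3 M), Et3B, air, toluene, 0 °C → rt
Reagents that add atoms: none
Why: Radical-chain dehalogenation with tin hydride turns CH2I into the methine CH3 group under neutral conditions, the high stannane concentration should trap the primary radical before aryl migration or cyclisation, and the cold neutral medium keeps the hydroxy iodide from closing to a tetrahydrofuran.

Step 16
Reactants: 24 the silyl ether of the target
Product: 25 1-[6-hydroxy-2-[(2S,4S)-4-hydroxy-4-(7-methoxy-2,2-dimethyl-2H-chromen-6-yl)pentan-2-yl]benzofuran-5-yl]ethanone (target)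
Conditions: Bu4NF, AcOH, THF, 0 °C
Reagents that add atoms: none
Why: Fluoride cleaves the aryl silyl ether through Si–F bond formation, and the acetic acid buffer should give the hydrogen-bonded o-hydroxyacetophenone without any acid or strong base reaching the tertiary benzylic alcohol.

**Compound list**

1 | 7-methoxy-2,2-dimethyl-2H-chromene | COc1ccc2C=CC(C)(C)Oc2c1 | starting material
2 | N-[(7-methoxy-2,2-dimethyl-2H-chromen-6-yl)methylidene]-N-methylmethanaminium dichlorophosphate | COc1cc2c(cc1C=[N+](C)C)C=CC(C)(C)O2.[O-]P(=O)(Cl)Cl | intermediate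
3 | 7-methoxy-2,2-dimethyl-2H-chromene-6-carbaldehyde | COc1cc2c(cc1C=O)C=CC(C)(C)O2 | intermediate
4 | 1-(7-methoxy-2,2-dimethyl-2H-chromen-6-yl)ethanol (racemic) | COc1cc2c(cc1C(C)O)C=CC(C)(C)O2 | intermediate
5 | 1-(7-methoxy-2,2-dimethyl-2H-chromen-6-yl)ethanone | COc1cc2c(cc1C(C)=O)C=CC(C)(C)O2 | intermediate
6 | 2-(7-methoxy-2,2-dimethyl-2H-chromen-6-yl)propan-2-ol | COc1cc2c(cc1C(C)(C)O)C=CC(C)(C)O2 | intermediate
7 | 2,4-dihydroxyacetophenone | CC(=O)c1ccc(O)cc1O | starting material
8 | 1-(2,4-dihydroxy-5-iodophenyl)ethanone | CC(=O)c1cc(I)c(O)cc1O | intermediate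
9 | but-3-yn-1-ol | OCCC#C | starting material
10 | 1-[2,4-dihydroxy-5-(4-hydroxybut-1-yn-1-yl)phenyl]ethanone | CC(=O)c1cc(C#CCCO)c(O)cc1O | intermediate
11 | 1-[6-hydroxy-2-(2-hydroxyethyl)benzofuran-5-yl]ethanone | CC(=O)c1cc2cc(CCO)oc2cc1O | intermediate
12 | 2-(5-acetyl-6-hydroxybenzofuran-2-yl)acetaldehyde | CC(=O)c1cc2cc(CC=O)oc2cc1O | intermediate
13 | 2-(5-acetyl-6-hydroxybenzofuran-2-yl)acetic acid | CC(=O)c1cc2cc(CC(=O)O)oc2cc1O | intermediate
14 | triisopropylsilyl 2-[5-acetyl-6-(triisopropylsilyloxy)benzofuran-2-yl]acetate | CC(=O)c1cc2cc(CC(=O)O[Si](C(C)C)(C(C)C)C(C)C)oc2cc1O[Si](C(C)C)(C(C)C)C(C)C | intermediate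
15 | 2-[5-acetyl-6-(triisopropylsilyloxy)benzofuran-2-yl]acetic acid | CC(=O)c1cc2cc(CC(=O)O)oc2cc1O[Si](C(C)C)(C(C)C)C(C)C | intermediate
16 | 2-[5-acetyl-6-(triisopropylsilyloxy)benzofuran-2-yl]acetyl chloride | CC(=O)c1cc2cc(CC(=O)Cl)oc2cc1O[Si](C(C)C)(C(C)C)C(C)C | intermediate
17 | lithium 2-(7-methoxy-2,2-dimethyl-2H-chromen-6-yl)propan-2-olate | COc1cc2c(cc1C(C)(C)[O-])C=CC(C)(C)O2.[Li+] | intermediate
18 | 2-(7-methoxy-2,2-dimethyl-2H-chromen-6-yl)propan-2-yl 2-[5-acetyl-6-(triisopropylsilyloxy)benzofuran-2-yl]acetate | COc1cc2c(cc1C(C)(C)OC(=O)Cc1cc3cc(C(C)=O)c(O[Si](C(C)C)(C(C)C)C(C)C)cc3o1)C=CC(C)(C)O2 | intermediate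
19 | 2-(7-methoxy-2,2-dimethyl-2H-chromen-6-yl)propan-2-yl 2-[5-acetyl-6-(triisopropylsilyloxy)benzofuran-2-yl]-2-diazoacetate | COc1cc2c(cc1C(C)(C)OC(=O)C(=[N+]=[N-])c1cc3cc(C(C)=O)c(O[Si](C(C)C)(C(C)C)C(C)C)cc3o1)C=CC(C)(C)O2 | intermediate
20 | (3S,5S)-3-[5-acetyl-6-(triisopropylsilyloxy)benzofuran-2-yl]-5-(7-methoxy-2,2-dimethyl-2H-chromen-6-yl)-5-methyldihydrofuran-2(3H)-one | COc1cc2c(cc1[C@@](C)(OC1=O)C[C@H]1c1cc3cc(C(C)=O)c(O[Si](C(C)C)(C(C)C)C(C)C)cc3o1)C=CC(C)(C)O2 | intermediate
21 | (2R,4S)-2-[5-(1-hydroxyethyl)-6-(triisopropylsilyloxy)benzofuran-2-yl]-4-(7-methoxy-2,2-dimethyl-2H-chromen-6-yl)pentane-1,4-diol (both epimers at the hydroxyethyl carbon) | COc1cc2c(cc1[C@@](C)(O)C[C@H](CO)c1cc3cc(C(C)O)c(O[Si](C(C)C)(C(C)C)C(C)C)cc3o1)C=CC(C)(C)O2 | intermediate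
22 | 1-[2-[(2R,4S)-1,4-dihydroxy-4-(7-methoxy-2,2-dimethyl-2H-chromen-6-yl)pentan-2-yl]-6-(triisopropylsilyloxy)benzofuran-5-yl]ethanone | COc1cc2c(cc1[C@@](C)(O)C[C@H](CO)c1cc3cc(C(C)=O)c(O[Si](C(C)C)(C(C)C)C(C)C)cc3o1)C=CC(C)(C)O2 | intermediate
23 | 1-[2-[(2S,4S)-4-hydroxy-1-iodo-4-(7-methoxy-2,2-dimethyl-2H-chromen-6-yl)pentan-2-yl]-6-(triisopropylsilyloxy)benzofuran-5-yl]ethanone | COc1cc2c(cc1[C@@](C)(O)C[C@H](CI)c1cc3cc(C(C)=O)c(O[Si](C(C)C)(C(C)C)C(C)C)cc3o1)C=CC(C)(C)O2 | intermediate
24 | 1-[2-[(2S,4S)-4-hydroxy-4-(7-methoxy-2,2-dimethyl-2H-chromen-6-yl)pentan-2-yl]-6-(triisopropylsilyloxy)benzofuran-5-yl]ethanone | COc1cc2c(cc1[C@@](C)(O)C[C@H](C)c1cc3cc(C(C)=O)c(O[Si](C(C)C)(C(C)C)C(C)C)cc3o1)C=CC(C)(C)O2 | intermediate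
25 | 1-[6-hydroxy-2-[(2S,4S)-4-hydroxy-4-(7-methoxy-2,2-dimethyl-2H-chromen-6-yl)pentan-2-yl]benzofuran-5-yl]ethanone | COc1cc2c(cc1[C@@](C)(O)C[C@H](C)c1cc3cc(C(C)=O)c(O)cc3o1)C=CC(C)(C)O2 | target

**Count and risks**

Total step count: 16. Longest linear sequence: 12 steps (steps 1–4 and 9–16, or equally steps 5–8 and 9–16).

Steps most likely to fail:

1. Step 11. The carbene may attack the electron-rich aryl ring or dimerise faster than it inserts into a primary C–H bond, or the two methyl groups may be poorly distinguished. The fallback uses known chemistry, sets out from ketone 5 and acid 15, and comes back at lactone 20. Catalytic asymmetric Corey–Chaykovsky epoxidation of 5 (Me3S(O)I, NaH, the LaLi3(binaphthoxide)3 complex with a triarylphosphine oxide additive, THF, rt), with the ligand enantiomer that gives the R epoxide, should give (R)-7-methoxy-2,2-dimethyl-6-(2-methyloxiran-2-yl)-2H-chromene F1. The lithium trianion of 15 (LiN(i-Pr)2, 3.1 equiv, THF, −78 → 0 °C, acetyl group enolised as well) opens F1 at its CH2 terminus. Buffered work-up should give (4S)-2-[5-acetyl-6-(triisopropylsilyloxy)benzofuran-2-yl]-4-hydroxy-4-(7-methoxy-2,2-dimethyl-2H-chromen-6-yl)pentanoic acid F2, which closes on standing to 20 together with its lactone C3 epimer, (3R,5S)-3-[5-acetyl-6-(triisopropylsilyloxy)benzofuran-2-yl]-5-(7-methoxy-2,2-dimethyl-2H-chromen-6-yl)-5-methyldihydrofuran-2(3H)-one F3. F3 is separated and equilibrated with DBU for recycling. Here the quaternary centre comes from the epoxidation and the methine centre from separation and equilibration.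

2. Step 9. The hindered alkoxide may act only as a base, so that the aryl ketene dimerises, or the tertiary ester may eliminate to the isopropenyl arene. The fallback sets out from 6 and comes back at 18, and it alkylates the acid oxygen instead of acylating the alcohol. Carbinol 6 with Cl3CCN and catalytic DBU (CH2Cl2, 0 °C) should give 2-(7-methoxy-2,2-dimethyl-2H-chromen-6-yl)propan-2-yl 2,2,2-trichloroacetimidate F4. F4 is used at once with acid 15 in CH2Cl2 at −20 °C → rt without added acid. Protonation of the imidate by the carboxylic acid and collapse of the tight ion pair should give 18, as in the preparation of 2-phenylisopropyl esters.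

3. Step 14. The tertiary hydroxyl may displace the activated primary oxygen or the iodide and close a tetrahydrofuran ring, or the tertiary benzylic alcohol may ionise under the phosphonium conditions. The fallback sets out from lactone 20 and comes back at 24, and it reduces the carbon at the aldehyde level so that it never becomes an sp3 electrophile. i-Bu2AlH (excess, CH2Cl2, −78 °C) should give (3S,5S)-3-[5-(1-hydroxyethyl)-6-(triisopropylsilyloxy)benzofuran-2-yl]-5-(7-methoxy-2,2-dimethyl-2H-chromen-6-yl)-5-methyltetrahydrofuran-2-ol F5, with the acetyl group reduced as well. TsNHNH2 (EtOH, rt) should give the open-chain N'-[(2R,4S)-4-hydroxy-2-[5-(1-hydroxyethyl)-6-(triisopropylsilyloxy)benzofuran-2-yl]-4-(7-methoxy-2,2-dimethyl-2H-chromen-6-yl)pentylidene]-4-methylbenzenesulfonohydrazide F6. Catecholborane, then NaOAc·3H2O (CHCl3, 0 °C → reflux), should give 1-[2-[(2S,4S)-4-hydroxy-4-(7-methoxy-2,2-dimethyl-2H-chromen-6-yl)pentan-2-yl]-6-(triisopropylsilyloxy)benzofuran-5-yl]ethanol F7. MnO2 (CH2Cl2, rt) then gives 24.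

Further compounds
F1 | step 11 | (R)-7-methoxy-2,2-dimethyl-6-(2-methyloxiran-2-yl)-2H-chromene | COc1cc2c(cc1[C@@]3(C)OC3)C=CC(C)(C)O2
F2 | step 11 | (4S)-2-[5-acetyl-6-(triisopropylsilyloxy)benzofuran-2-yl]-4-hydroxy-4-(7-methoxy-2,2-dimethyl-2H-chromen-6-yl)pentanoic acid (both C2 epimers) | COc1cc2c(cc1[C@@](C)(O)CC(C(=O)O)c1cc3cc(C(C)=O)c(O[Si](C(C)C)(C(C)C)C(C)C)cc3o1)C=CC(C)(C)O2
F3 | step 11 | (3R,5S)-3-[5-acetyl-6-(triisopropylsilyloxy)benzofuran-2-yl]-5-(7-methoxy-2,2-dimethyl-2H-chromen-6-yl)-5-methyldihydrofuran-2(3H)-one | COc1cc2c(cc1[C@@](C)(OC1=O)C[C@@H]1c1cc3cc(C(C)=O)c(O[Si](C(C)C)(C(C)C)C(C)C)cc3o1)C=CC(C)(C)O2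
F4 | step 9 | 2-(7-methoxy-2,2-dimethyl-2H-chromen-6-yl)propan-2-yl 2,2,2-trichloroacetimidate | COc1cc2c(cc1C(C)(C)OC(=N)C(Cl)(Cl)Cl)C=CC(C)(C)O2
F5 | step 14 | (3S,5S)-3-[5-(1-hydroxyethyl)-6-(triisopropylsilyloxy)benzofuran-2-yl]-5-(7-methoxy-2,2-dimethyl-2H-chromen-6-yl)-5-methyltetrahydrofuran-2-ol (anomers, both epimers at the hydroxyethyl carbon) | COc1cc2c(cc1[C@@](C)(OC1O)C[C@H]1c1cc3cc(C(C)O)c(O[Si](C(C)C)(C(C)C)C(C)C)cc3o1)C=CC(C)(C)O2
F6 | step 14 | N'-[(2R,4S)-4-hydroxy-2-[5-(1-hydroxyethyl)-6-(triisopropylsilyloxy)benzofuran-2-yl]-4-(7-methoxy-2,2-dimethyl-2H-chromen-6-yl)pentylidene]-4-methylbenzenesulfonohydrazide | COc1cc2c(cc1[C@@](C)(O)C[C@H](C=NNS(=O)(=O)c1ccc(C)cc1)c1cc3cc(C(C)O)c(O[Si](C(C)C)(C(C)C)C(C)C)cc3o1)C=CC(C)(C)O2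
F7 | step 14 | 1-[2-[(2S,4S)-4-hydroxy-4-(7-methoxy-2,2-dimethyl-2H-chromen-6-yl)pentan-2-yl]-6-(triisopropylsilyloxy)benzofuran-5-yl]ethanol | COc1cc2c(cc1[C@@](C)(O)C[C@H](C)c1cc3cc(C(C)O)c(O[Si](C(C)C)(C(C)C)C(C)C)cc3o1)C=CC(C)(C)O2
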